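**Retrosynthetic overview**
1. The (2R)-hemiketal comes from the racemate: the pyranone ring closes last, by addition of the ring-A phenol to the central ketone of the open 1,3-diketo acid, and the configuration is fixed by crystallisation as an alkaloid salt.
2. The open diketo acid comes from ring B, made by aldol aromatisation of a 3,5,7-triketo acid released from a 6-(2-oxoalkyl)-4-hydroxy-2-pyranone; the central ketone is masked as a dioxolane.
3. Ring A comes from aldol aromatisation of a linear 2,4,6,8-tetraketone.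
4. The C24 chain is assembled in polyketide order from C13 + C5 + C6: tridecane-2,4,6-trione, the ethylene ketal of dimethyl 3-oxopentanedioate, and 4-hydroxy-6-methyl-2-pyranone.
5. Ring order: ring A, then ring B, then the pyranone.

Assumption: the hemiketal carbon epimerises in solution through the achiral open diketone, so it is fixed only at the end; which cinchona salt crystallises with the (2R)-acid cannot be predicted, so whichever of quinidine and quinine delivers the drawn enantiomer is taken.

**Step 1**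
Reactants: 1 pentane-2,4-dione; 2 methyl octanoate
Product: 3 tridecane-2,4,6-trione
Conditions: 1 (2.2 equiv), LiN(i-Pr)2 (4.4 equiv, commercial solution), THF, 0 °C; 2 (1.0 equiv), 0 °C → rt; cold 1 M HCl
Reagents that add atoms: none
Why: Claisen-type acylation of the terminal carbanion of the diketone dianion by the ester (the second equivalent of dianion is consumed by the more acidic triketone), a standard route to 1,3,5-triketones; no stereocentre.

**Step 2**
Reactants: 4 dimethyl 3-oxopentanedioate
Product: 5 dimethyl 2,2'-(1,3-dioxolane-2,2-diyl)diacetate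
Conditions: HOCH2CH2OH (3 equiv), p-TsOH·H2O (5 mol %), toluene, Dean–Stark, reflux
Reagents that add atoms: ethylene glycol, OCCO
Why: acid-catalysed ketalisation with azeotropic removal of water, which masks the central carbonyl so that it is neither an aldol electrophile nor a source of acidic methylenes in the later polyanion and cyclisation steps; no stereocentre.

**Step 3**
Reactants: 3 tridecane-2,4,6-trione; 5 dimethyl 2,2'-(1,3-dioxolane-2,2-diyl)diacetate
Product: 7 methyl 2-{2-[2-(2-heptyl-4,6-dihydroxyphenyl)-2-oxoethyl]-1,3-dioxolan-2-yl}acetate, via tetraketone ester 6 (not isolated)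
Conditions: 3 (2.2 equiv), LiN(i-Pr)2 (6.8 equiv), THF, 0 °C, 1 h; 5 (1.0 equiv), −40 → 0 °C; cold 1 M HCl to pH 4, extract; then MeOH–aq. NaHCO3 (pH ≈ 8.5), rt, 12 h
Reagents that add atoms: none
Why: Claisen-type acylation of the terminal methyl carbanion of the triketone trianion by one ester of 5 gives the linear tetraketone, whose methylene between the two carbonyls nearest the ketal attacks the heptyl ketone in a polyketide-type intramolecular aldol condensation (then dehydration and enolisation to the resorcinol), the opposite closure onto the ketone flanked by the quaternary ketal carbon being sterically disfavoured and all other aldol partners being removed by the ketal; no stereocentre.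

**Step 4**
Reactants: 7 methyl 2-{2-[2-(2-heptyl-4,6-dihydroxyphenyl)-2-oxoethyl]-1,3-dioxolan-2-yl}acetate; 8 4-hydroxy-6-methyl-2H-pyran-2-one
Product: 13 racemic 2-[(5-heptyl-2,7-dihydroxy-4-oxo-3,4-dihydro-2H-chromen-2-yl)methyl]-4,6-dihydroxybenzoic acid, via pyrone ketone 9 (not isolated), via triketo acid 10 (not isolated), via resorcylic acid ketal 11 (not isolated), via open diketo acid 12 (not isolated)
Conditions: 8 (4 equiv), LiN(i-Pr)2 (8.2 equiv), THF–DMPU, −78 → 0 °C; 7 as its dilithium phenoxide [LiN(i-Pr)2, 2.1 equiv], 0 °C → rt, 4 h; then degassed 2 M aq. KOH–MeOH, rt, 36 h (Ar); then HCl to pH 1, THF–H2O, rt, 4 h; reversed-phase chromatography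
Reagents that add atoms: water, O
Why: the 6-methyl carbanion of the pyranone dianion is acylated by the ester of 7 (the aryl ketone is shielded as a bis-phenoxide), aqueous KOH opens the 2-pyranone to the 3,5,7-triketo acid whose C-2 closes onto the C-7 ketone in the same aldol aromatisation that turns 6-acetonyl-4-hydroxy-2-pyranone into orsellinic acid (a carboxylate cannot undergo the Claisen alternative), and aqueous acid then removes the dioxolane so that the ring-A phenol adds to the freed central ketone in a spontaneous hemiketalisation that forms the new stereocentre as a racemate.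

**Step 5**
Reactants: 13 racemic 2-[(5-heptyl-2,7-dihydroxy-4-oxo-3,4-dihydro-2H-chromen-2-yl)methyl]-4,6-dihydroxybenzoic acid
Product: 14 quinidine or quinine salt of 2-{[(2R)-5-heptyl-2,7-dihydroxy-4-oxo-3,4-dihydro-2H-chromen-2-yl]methyl}-4,6-dihydroxybenzoic acid
Conditions: quinidine or quinine (1.0 equiv, alkaloid chosen for the 2R configuration of 14), EtOAc–i-PrOH (9:1), 45 → 20 °C, seeded slurry aged 72 h; filter, wash with cold EtOAc
Reagents that add atoms: quinidine or quinine, COC1=CC2=C(C=CN=C2C=C1)C(C3CC4CCN3CC4C=C)O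
Why: Proposed new method: crystallisation-induced asymmetric transformation, in which the two hemiketal enantiomers interconvert in solution through the achiral open diketone 12 (amine-catalysed ring-chain tautomerism) while only the less soluble diastereomeric salt leaves the solution, so the whole batch is funnelled into one configuration and the C-2 stereocentre is set by the salt lattice; the closest known reaction type is the dynamic diastereomeric-salt resolution of epimerisable acids and lactols with cinchona alkaloids.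

**Step 6**
Reactants: 14 quinidine or quinine salt of 2-{[(2R)-5-heptyl-2,7-dihydroxy-4-oxo-3,4-dihydro-2H-chromen-2-yl]methyl}-4,6-dihydroxybenzoic acid
Product: 15 2-{[(2R)-5-heptyl-2,7-dihydroxy-4-oxo-3,4-dihydro-2H-chromen-2-yl]methyl}-4,6-dihydroxybenzoic acid
Conditions: EtOAc / 0.1 M aq. HCl, 0 °C, 5 min; Na2SO4; evaporate below 10 °C; store the solid at −20 °C
Reagents that add atoms: none
Why: proton transfer only (salt break), with the alkaloid passing into the cold aqueous acid and the free acid staying in ethyl acetate, and since ring opening is the sole racemisation path the configuration set in step 5 is kept by working cold, briefly and without base.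

**Compound list**
1 | pentane-2,4-dione | CC(=O)CC(C)=O | starting material
2 | methyl octanoate | CCCCCCCC(=O)OC | starting material
3 | tridecane-2,4,6-trione | CCCCCCCC(=O)CC(=O)CC(C)=O | intermediate
4 | dimethyl 3-oxopentanedioate | COC(=O)CC(=O)CC(=O)OC | starting material
5 | dimethyl 2,2'-(1,3-dioxolane-2,2-diyl)diacetate | COC(=O)CC1(CC(=O)OC)OCCO1 | intermediate
6 | methyl 2-[2-(2,4,6,8-tetraoxopentadecyl)-1,3-dioxolan-2-yl]acetate (tetraketone ester) | CCCCCCCC(=O)CC(=O)CC(=O)CC(=O)CC1(CC(=O)OC)OCCO1 | intermediate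
7 | methyl 2-{2-[2-(2-heptyl-4,6-dihydroxyphenyl)-2-oxoethyl]-1,3-dioxolan-2-yl}acetate | CCCCCCCc1cc(O)cc(O)c1C(=O)CC1(CC(=O)OC)OCCO1 | intermediate
8 | 4-hydroxy-6-methyl-2H-pyran-2-one | CC1=CC(O)=CC(=O)O1 | starting material
9 | 6-(3-{2-[2-(2-heptyl-4,6-dihydroxyphenyl)-2-oxoethyl]-1,3-dioxolan-2-yl}-2-oxopropyl)-4-hydroxy-2H-pyran-2-one (pyrone ketone) | CCCCCCCc1cc(O)cc(O)c1C(=O)CC1(CC(=O)CC2=CC(O)=CC(=O)O2)OCCO1 | intermediate
10 | 8-{2-[2-(2-heptyl-4,6-dihydroxyphenyl)-2-oxoethyl]-1,3-dioxolan-2-yl}-3,5,7-trioxooctanoic acid (triketo acid) | CCCCCCCc1cc(O)cc(O)c1C(=O)CC1(CC(=O)CC(=O)CC(=O)CC(=O)O)OCCO1 | intermediate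
11 | 2-({2-[2-(2-heptyl-4,6-dihydroxyphenyl)-2-oxoethyl]-1,3-dioxolan-2-yl}methyl)-4,6-dihydroxybenzoic acid (resorcylic acid ketal) | CCCCCCCc1cc(O)cc(O)c1C(=O)CC1(Cc2cc(O)cc(O)c2C(=O)O)OCCO1 | intermediate
12 | 2-[4-(2-heptyl-4,6-dihydroxyphenyl)-2,4-dioxobutyl]-4,6-dihydroxybenzoic acid (open diketo acid) | CCCCCCCc1cc(O)cc(O)c1C(=O)CC(=O)Cc1cc(O)cc(O)c1C(=O)O | intermediate
13 | racemic 2-[(5-heptyl-2,7-dihydroxy-4-oxo-3,4-dihydro-2H-chromen-2-yl)methyl]-4,6-dihydroxybenzoic acid | CCCCCCCc1cc(O)cc2c1C(=O)CC(O)(Cc1cc(O)cc(O)c1C(=O)O)O2 | intermediate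
14 | quinidine or quinine salt of the (2R)-acid (alkaloid drawn without its configuration, here and in step 5) | CCCCCCCc1cc(O)cc2c1C(=O)C[C@@](O)(Cc1cc(O)cc(O)c1C(=O)[O-])O2.COC1=CC2=C(C=CN=C2C=C1)C(C3CC4CC[NH+]3CC4C=C)O | intermediate
15 | 2-{[(2R)-5-heptyl-2,7-dihydroxy-4-oxo-3,4-dihydro-2H-chromen-2-yl]methyl}-4,6-dihydroxybenzoic acid | CCCCCCCc1cc(O)cc2c1C(=O)C[C@@](O)(Cc1cc(O)cc(O)c1C(=O)O)O2 | target

**Totals**
Total steps: 6. Longest linear sequence: 5 (step 1 or step 2, then steps 3, 4, 5, 6).

**Steps most likely to fail**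

Step 3. The third deprotonation of 3 may go to the heptyl α-methylene instead of the methyl, the α-protons of 5 may quench the trianion, and the tetraketone may close the other way to the isomeric octanoylresorcinol. The fallback sets out from 2 and comes back at 7; it makes ring A by a dioxinone aromatisation that has only one possible aldol mode. Commercial 2,2,6-trimethyl-4H-1,3-dioxin-4-one is C-acetylated (LiN(SiMe3)2, AcCl, THF, −78 °C) to 2,2-dimethyl-6-(2-oxopropyl)-4H-1,3-dioxin-4-one F1. The dianion of F1 is acylated by 2 to 6-(2,4-dioxoundecyl)-2,2-dimethyl-4H-1,3-dioxin-4-one F2. Et3N in CH2Cl2 closes F2 to 5-heptyl-7-hydroxy-2,2-dimethyl-4H-1,3-benzodioxin-4-one F3. The lithium enolate of 5 opens this salicylate acetonide, used as its lithium phenoxide, with loss of acetone to methyl 2-{2-[1-(2-heptyl-4,6-dihydroxyphenyl)-3-methoxy-1,3-dioxopropan-2-yl]-1,3-dioxolan-2-yl}acetate F4. Krapcho removal of the activated methoxycarbonyl group (LiCl, wet DMSO, 120 °C) then gives 7.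

Step 4. The pyranone dianion is poorly soluble and must acylate an ester that carries two phenoxides; the dioxolane next to an enolisable ester may open under strong base; and in the acid stage the product may dehydrate to the chromone or isocoumarin or lose CO2 if pushed. The fallback sets out from 5 and comes back at 11; it builds ring B first and by the neutral dioxinone mode. The dianion of F1 is acylated by 5 to methyl 2-{2-[5-(2,2-dimethyl-4-oxo-4H-1,3-dioxin-6-yl)-2,4-dioxopentyl]-1,3-dioxolan-2-yl}acetate F5. Et3N in CH2Cl2 aromatises F5 to methyl 2-{2-[(7-hydroxy-2,2-dimethyl-4-oxo-4H-1,3-benzodioxin-5-yl)methyl]-1,3-dioxolan-2-yl}acetate F6. The trianion of 3 is acylated by the remaining ester of F6 to 7-hydroxy-2,2-dimethyl-5-{[2-(2,4,6,8-tetraoxopentadecyl)-1,3-dioxolan-2-yl]methyl}-4H-1,3-benzodioxin-4-one F7, which closes at pH 8.5 to 5-({2-[2-(2-heptyl-4,6-dihydroxyphenyl)-2-oxoethyl]-1,3-dioxolan-2-yl}methyl)-7-hydroxy-2,2-dimethyl-4H-1,3-benzodioxin-4-one F8. Aqueous KOH opens the acetonide lactone of F8 to 11, which is taken on with aqueous HCl as in step 4.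

Step 5. No salt may crystallise, the crystal may hold the (2S)-acid with either alkaloid, or epimerisation in the mother liquor may be too slow. The fallback sets out from 13 and comes back at 15, bypassing 14. The racemate is separated by preparative chromatography on a chiral stationary phase (supercritical CO2–MeOH with 0.1 % HCO2H, cold collection). The unwanted enantiomer is re-racemised through 12 by standing in MeOH with a trace of Et3N and recycled. No new compound is made.

**Further compounds**
F1 | step 3 | 2,2-dimethyl-6-(2-oxopropyl)-4H-1,3-dioxin-4-one | CC(=O)CC1=CC(=O)OC(C)(C)O1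
F2 | step 3 | 6-(2,4-dioxoundecyl)-2,2-dimethyl-4H-1,3-dioxin-4-one | CCCCCCCC(=O)CC(=O)CC1=CC(=O)OC(C)(C)O1
F3 | step 3 | 5-heptyl-7-hydroxy-2,2-dimethyl-4H-1,3-benzodioxin-4-one | CCCCCCCc1cc(O)cc2OC(C)(C)OC(=O)c12
F4 | step 3 | methyl 2-{2-[1-(2-heptyl-4,6-dihydroxyphenyl)-3-methoxy-1,3-dioxopropan-2-yl]-1,3-dioxolan-2-yl}acetate | CCCCCCCc1cc(O)cc(O)c1C(=O)C(C(=O)OC)C1(CC(=O)OC)OCCO1
F5 | step 4 | methyl 2-{2-[5-(2,2-dimethyl-4-oxo-4H-1,3-dioxin-6-yl)-2,4-dioxopentyl]-1,3-dioxolan-2-yl}acetate | COC(=O)CC1(CC(=O)CC(=O)CC2=CC(=O)OC(C)(C)O2)OCCO1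
F6 | step 4 | methyl 2-{2-[(7-hydroxy-2,2-dimethyl-4-oxo-4H-1,3-benzodioxin-5-yl)methyl]-1,3-dioxolan-2-yl}acetate | COC(=O)CC1(Cc2cc(O)cc3OC(C)(C)OC(=O)c23)OCCO1
F7 | step 4 | 7-hydroxy-2,2-dimethyl-5-{[2-(2,4,6,8-tetraoxopentadecyl)-1,3-dioxolan-2-yl]methyl}-4H-1,3-benzodioxin-4-one | CCCCCCCC(=O)CC(=O)CC(=O)CC(=O)CC1(Cc2cc(O)cc3OC(C)(C)OC(=O)c23)OCCO1
F8 | step 4 | 5-({2-[2-(2-heptyl-4,6-dihydroxyphenyl)-2-oxoethyl]-1,3-dioxolan-2-yl}methyl)-7-hydroxy-2,2-dimethyl-4H-1,3-benzodioxin-4-one | CCCCCCCc1cc(O)cc(O)c1C(=O)CC1(Cc2cc(O)cc3OC(C)(C)OC(=O)c23)OCCO1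
F0 | step 5 | none | none
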